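**Assumption:** the target, 2,3,5-tribromo-6-(2-bromophenoxy)phenol, has no stereocentre and no hindered axis that could be resolved. It is achiral, so there is no configuration to set.

## Retrosynthetic overview
1. The phenol OH comes from an aryl iodide by chemoselective I/Mg exchange, borylation and oxidation. Iodine serves as a masked hydroxyl next to the ether oxygen.
2. Key step: the diaryl ether C–O bond and that C–I bond both come from one iodine(III) reagent. This avoids an Ullmann, SNAr or Chan–Lam coupling. 2,4,5-Tribromophenol is iodonylated at its only free ortho position, then the 2-bromophenyl group migrates 1,4 from I to O.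
3. 2,4,5-Tribromophenol comes from symmetrical 1,2,4,5-tetrabromobenzene by exchange of one Br for OH, which fixes the difficult pattern (H para to the final OH) without any bromination.
4. The iodane comes from 1-bromo-2-iodobenzene by oxidation.
5. No ring is built. Both benzene rings are bought and all four bromines are present from the start.

## Route

**Step 1**
Reactants: 1 1,2,4,5-tetrabromobenzene
Product: 4 2,4,5-tribromophenol, via 2,4,5-tribromophenylmagnesium chloride 2 (not isolated), via dimethyl (2,4,5-tribromophenyl)boronate 3 (not isolated)
Conditions: iPrMgCl·LiCl (1.05 equiv), THF, −40 °C, 1 h; B(OMe)3, −40 to 0 °C; then AcOH, 30% H2O2, 0 °C to rt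
Reagents that add atoms: hydrogen peroxide OO (the O of 4); isopropylmagnesium chloride CC(C)[Mg]Cl (MgCl of 2 only); trimethyl borate COB(OC)OC (B(OMe)2 of 3 only)
Why: Knochel Br/Mg exchange followed by borylation and oxidation works here because all four bromines of 1 are equivalent, so a single exchange gives one product, and the ortho-bromo Grignard does not lose MgBrCl to an aryne at −40 °C.

**Step 2**
Reactants: 5 1-bromo-2-iodobenzene
Product: 6 1-bromo-2-(diacetoxy-λ3-iodanyl)benzene
Conditions: 35–40% AcOOH in AcOH, 30 °C, 12 h; precipitate with water
Reagents that add atoms: peracetic acid CC(=O)OO; acetic acid CC(=O)O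
Why: This is the classical peracid oxidation of an iodoarene to a (diacetoxyiodo)arene, in which only iodine is oxidised and the ortho C–Br bond is inert.

**Step 3 (key step)**
Reactants: 4 2,4,5-tribromophenol; 6 1-bromo-2-(diacetoxy-λ3-iodanyl)benzene
Product: 8 1,2,5-tribromo-4-(2-bromophenoxy)-3-iodobenzene, via 3,4,6-tribromo-2-[(2-bromophenyl)iodonio]phenolate 7 (not isolated)
Conditions: MeCN, 0 °C to rt, 4 h; then 80 °C, 12 h
Reagents that add atoms: none
Why: Proposed new method: acidic, electron-poor phenols (4 should have a pKa near 7, like 4-nitrophenol) exchange acetate on ArI(OAc)2 and are then attacked by I(III) at a free ortho carbon, here the only open ortho/para site, to give iodonium phenolate 7, which on heating collapses through a five-membered ipso attack of O⁻ on the 2-bromophenyl carbon (Smiles-type ligand coupling, helped by the ortho-bromine) to place the aryl on O and leave iodine on the ring. The closest known reaction type is the formation and thermal 1,4 I-to-O aryl migration of nitro-substituted aryliodonium phenolates to give 2-iodo diaryl ethers, and the new elements are the polybromophenol substrate and the one-pot execution.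

**Step 4**
Reactants: 8 1,2,5-tribromo-4-(2-bromophenoxy)-3-iodobenzene
Product: 11 2,3,5-tribromo-6-(2-bromophenoxy)phenol, via [2,3,5-tribromo-6-(2-bromophenoxy)phenyl]magnesium chloride 9 (not isolated), via dimethyl [2,3,5-tribromo-6-(2-bromophenoxy)phenyl]boronate 10 (not isolated)
Conditions: iPrMgCl·LiCl (1.05 equiv), THF, −78 °C, 30 min; B(OMe)3 (3 equiv), −78 to 0 °C; then AcOH, 30% H2O2, 0 °C to rt
Reagents that add atoms: hydrogen peroxide OO (the O of 11); isopropylmagnesium chloride CC(C)[Mg]Cl (MgCl of 9 only); trimethyl borate COB(OC)OC (B(OMe)2 of 10 only)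
Why: Knochel I/Mg exchange on an electron-poor ring is far faster than Br/Mg exchange at −78 °C, so only the C–I bond is metalated, and borylation with acidic peroxide oxidation gives the phenol without the base and heat that would close 11 to a dibenzo-p-dioxin.

## Compound list
1 | 1,2,4,5-tetrabromobenzene | Brc1cc(Br)c(Br)cc1Br | starting material
2 | 2,4,5-tribromophenylmagnesium chloride | Cl[Mg]c1cc(Br)c(Br)cc1Br | intermediate
3 | dimethyl (2,4,5-tribromophenyl)boronate | COB(OC)c1cc(Br)c(Br)cc1Br | intermediate
4 | 2,4,5-tribromophenol | Oc1cc(Br)c(Br)cc1Br | intermediate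
5 | 1-bromo-2-iodobenzene | Brc1ccccc1I | starting material
6 | 1-bromo-2-(diacetoxy-λ3-iodanyl)benzene | CC(=O)OI(OC(C)=O)c1ccccc1Br | intermediate
7 | 3,4,6-tribromo-2-[(2-bromophenyl)iodonio]phenolate (zwitterion) | [O-]c1c(Br)cc(Br)c(Br)c1[I+]c1ccccc1Br | intermediate
8 | 1,2,5-tribromo-4-(2-bromophenoxy)-3-iodobenzene (I ortho to the ether O, between OAr and Br) | Brc1ccccc1Oc1c(Br)cc(Br)c(Br)c1I | intermediate
9 | [2,3,5-tribromo-6-(2-bromophenoxy)phenyl]magnesium chloride | Cl[Mg]c1c(Br)c(Br)cc(Br)c1Oc1ccccc1Br | intermediate
10 | dimethyl [2,3,5-tribromo-6-(2-bromophenoxy)phenyl]boronate | COB(OC)c1c(Br)c(Br)cc(Br)c1Oc1ccccc1Br | intermediate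
11 | 2,3,5-tribromo-6-(2-bromophenoxy)phenol (achiral) | Oc1c(Br)c(Br)cc(Br)c1Oc1ccccc1Br | target

## Step count
Total step count: 4.
Longest linear sequence: 3 (1 → 4 → 8 → 11). Step 2 is a one-step side branch.

## Steps most likely to fail and their fallbacks

**Step 3.** The risks are oxidative dearomatisation of 4 at the brominated para carbon instead of ortho C–I bond formation, and a sluggish migration.
- The fallback separates the two bond formations. It sets out from 4 and from 5 and comes back to the route at 8.
- Compound 4 is iodinated at its only free ortho position (NIS, catalytic TFA, MeCN) to give 3,4,6-tribromo-2-iodophenol F1.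
- In parallel, 5 is oxidised with mCPBA and TsOH and trapped with 1,3,5-trimethoxybenzene to give (2-bromophenyl)(2,4,6-trimethoxyphenyl)iodonium tosylate F2.
- Metal-free intermolecular O-arylation of F1 with F2 (K2CO3, toluene, 60 °C) transfers the 2-bromophenyl group, because the electron-rich trimethoxyphenyl ligand stays on iodine. This delivers 8.

**Step 4.** The risks are aryne loss from the ortho-bromo Grignard 9 before the hindered borylation, and protodeboronation of 10.
- The fallback avoids any aryl-metal species. It sets out from 8 and comes back at 11.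
- A copper-catalysed Ullmann-type etherification of the C–I bond is run with 4-methoxybenzyl alcohol (CuI, 1,10-phenanthroline, Cs2CO3, toluene, 90 °C; I reacts before Br). It gives 1,2,5-tribromo-4-(2-bromophenoxy)-3-[(4-methoxybenzyl)oxy]benzene F3.
- The oxygen is kept protected so that no free phenoxide can close onto the 2-bromophenyl ring under copper.
- TFA in CH2Cl2 at rt then removes the PMB group to give 11.

**Step 1.** The risks are the poor solubility of 1, double exchange, and aryne formation from 2.
- The fallback replaces metalation by copper-catalysed nucleophilic substitution. It sets out from 1 and comes back at 4.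
- Compound 1, used in excess, reacts with NaOMe and CuBr in DMF/MeOH at 100 °C to give 2,4,5-tribromoanisole F4. This product is more electron-rich than 1 and therefore reacts further only slowly.
- BBr3 in CH2Cl2 cleaves the methyl ether to give 4.

## Further compounds
F1 | step 3 | 3,4,6-tribromo-2-iodophenol | Oc1c(Br)cc(Br)c(Br)c1I
F2 | step 3 | (2-bromophenyl)(2,4,6-trimethoxyphenyl)iodonium tosylate | COc1cc(OC)c([I+]c2ccccc2Br)c(OC)c1.Cc1ccc(S(=O)(=O)[O-])cc1
F3 | step 4 | 1,2,5-tribromo-4-(2-bromophenoxy)-3-[(4-methoxybenzyl)oxy]benzene | COc1ccc(COc2c(Br)c(Br)cc(Br)c2Oc2ccccc2Br)cc1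
F4 | step 1 | 2,4,5-tribromoanisole | COc1cc(Br)c(Br)cc1Br
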